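The constants used here are invented, and the outcome is calculated.

Starting material cannot reach target in this flask without first becoming intermediate, so I kept the books on what was left of it and not on what had been made.

starting material 2.0 M; gas 200 mM (held); catalyst 10 mol%; time 12 s

* how much target there is at 12 s, in percent of the starting material charged
* the change that raises the amount of target at 12 s, in percent of the starting material charged most ("none" if none brings more than 2 percentage points) (cedar / birch / maple / none)
* amount of target at 12 s, in percent of the starting material charged, after birch

- cedar: doubling the amount of catalyst, all else as stated
- birch: doubling the transfer coefficient of step 3, all else as stated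
- maple: doubling the saturation concentration of gas, all else as stated

    starting material + catalyst ⇌ catalyst + intermediate (K1 = 0.38, k1 = 0.65 /M/s)
    partner + catalyst + intermediate ⇌ catalyst + target (K2 = 43 /M, k2 = 1.3 /M²/s)
    gas ⇌ partner, rate k3*(csat - [partner]) (k3 = 1.5 /s, csat = 200 mM)
    2 partner → homo dimer (k4 = 0.54 /M/s)

Under catalyst, step 1 turns starting material into intermediate and back, step 2 joins intermediate to dissolved partner to give target, step 3 feeds partner from the held gas, and step 4 spends partner on homo dimer. I kept the ledger on starting material as the limiting reagent: the gas is held, and step 3 could deliver up to 180 % of the charge into a solution kept empty, more than the charge itself.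

In this flask [catalyst] was 0.200 M, and I reckoned a relaxation time for step 1 of 2.12 s, shorter than the run. I therefore took free starting material and intermediate as one pool, with a share 27.5 % standing as intermediate. Balancing step 3 against step 4 and leaving aside what step 2 uses, I put [partner] at 0.177 M. The rate constant of step 2 times [catalyst], [partner] and that share is the pseudo-first-order constant at which the pool drains, my drain constant, 0.0127 /s. I neglected the back reaction of step 2. Counted from the end of the relaxation time, I reckoned this flask to keep 88.2 % of its pool, and my ledger closed thus:

| Entry at 12 s | Share of the charge |
|---|---|
| Free starting material | 63.9 % |
| Intermediate | 24.3 % |
| Target | 11.8 % |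

The forecast gave 10.7 %, chose cedar and put birch at 11.5 %, holding that “step 2 is the slow step”. My 11.8 % stood above its figure.

The simulation gave 10.2 % of target. Cedar gained 9.3 percentage points, maple 7.2 points and birch 0.83 points, so cedar came first, and birch reached 11.0 %.

This flask's result left 89.8 % of the pool, a reading of 0.0109 /s for the drain constant against my 0.0127 /s. The neighbour flask held 1.2 M of starting material at the same loading, so its [catalyst] was 0.120 M. With my [partner] unchanged, its drain constant came to 0.00762 /s and its relaxation time to 3.53 s. By my reckoning that kept 93.8 % of the neighbour's pool and made 6.20 % of target. The neighbour flask gave 5.78 % of target, with 71 % of its starting material still unbound.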